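The 4-hydroxy-2-pyrone ring is cut into a malonyl unit and a ketone enol. C2', C3' and C4' (pyrone atoms primed), with the bridging methylene already on C3', are an arylmethylmalonyl fragment; O1', C6' (ethyl) and C5' (methyl) are the enol of symmetrical 3-pentanone. One [3+3] annulation of 2-[2,4,6-tris(benzyloxy)benzyl]malonyl dichloride with the trimethylsilyl enol ether of 3-pentanone forms C4'–C5' and O1'–C2' and closes the pyrone on a symmetrical, fully protected phloroglucinol. Hydrogenolysis, one acylation, one C-alkylation and a palladium-catalysed enantioselective closure of the dihydrofuran then complete the arene.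

Key step: step 6

Remark: both stereocentres of the target are read as R; arene positions in 15 and 19 are named by their relation to the acyl group.

Step 1
Reactants: 1 2,4,6-trihydroxybenzaldehyde
Product: 2 2,4,6-tris(benzyloxy)benzaldehyde
Conditions: BnBr (3.5 equiv), K2CO3 (4 equiv), DMF, 60 °C
Reagents that add atoms: benzyl bromide, BrCc1ccccc1
Why: Williamson etherification, in which the formyl group damps ring nucleophilicity so that C-benzylation should stay minor and warming drives the two hydrogen-bonded ortho hydroxyls to completion.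

Step 2
Reactants: 2 2,4,6-tris(benzyloxy)benzaldehyde; 3 Meldrum's acid (2,2-dimethyl-1,3-dioxane-4,6-dione)
Product: 5 5-[2,4,6-tris(benzyloxy)benzyl]-2,2-dimethyl-1,3-dioxane-4,6-dione, via arylidene Meldrum's acid 4 (not isolated)
Conditions: Hantzsch ester (1.1 equiv), L-proline (20 mol%), EtOH, rt to 40 °C
Reagents that add atoms: none
Why: Reductive Knoevenagel alkylation, in which proline-mediated condensation gives arylidene 4 and hydride transfer from the Hantzsch ester reduces it in the same flask before a second Meldrum's acid can add; no stereocentre is formed.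

Step 3
Reactants: 5 5-[2,4,6-tris(benzyloxy)benzyl]-2,2-dimethyl-1,3-dioxane-4,6-dione
Product: 6 2-[2,4,6-tris(benzyloxy)benzyl]malonic acid
Conditions: aq. HCl (3 M), THF, 60 °C
Reagents that add atoms: water, O
Why: Acid-catalysed hydrolysis of the isopropylidene acylal should release acetone and the malonic acid well below the temperature of ketene formation or decarboxylation, aryl benzyl ethers tolerate dilute aqueous acid, and base is avoided because the Meldrum's acid anion resists hydroxide.

Step 4
Reactants: 6 2-[2,4,6-tris(benzyloxy)benzyl]malonic acid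
Product: 7 2-[2,4,6-tris(benzyloxy)benzyl]malonyl dichloride
Conditions: 1-chloro-N,N,2-trimethylprop-1-en-1-amine (2.2 equiv), CH2Cl2, 0 °C to rt; concentrate, use crude
Reagents that add atoms: 1-chloro-N,N,2-trimethylprop-1-en-1-amine, CC(C)=C(Cl)N(C)C
Why: Acid chloride formation with an α-chloroenamine under neutral conditions, chosen because oxalyl chloride/DMF or SOCl2 would attack the trialkoxyarene and release HCl next to the benzyl ethers; the neutral amide co-product is carried along.

Step 5
Reactants: 8 3-pentanone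
Product: 9 (Z)-trimethyl(pent-2-en-3-yloxy)silane
Conditions: TMSCl, Et3N, DMF, 80 °C; pentane extraction, distillation
Reagents that add atoms: chlorotrimethylsilane, C[Si](C)(C)Cl
Why: Thermodynamic silyl enol ether formation; the symmetrical ketone has one enolisation regiochemistry, the Z isomer should predominate, and any E isomer leads to the same pyrone.

Step 6
Reactants: 7 2-[2,4,6-tris(benzyloxy)benzyl]malonyl dichloride; 9 (Z)-trimethyl(pent-2-en-3-yloxy)silane
Product: 11 6-ethyl-4-hydroxy-5-methyl-3-[2,4,6-tris(benzyloxy)benzyl]-2H-pyran-2-one, via diketo acid chloride 10 (not isolated)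
Conditions: 9 (1.3 equiv), Et2O/CH2Cl2, −78 °C to rt
Reagents that add atoms: none
Why: The nucleophilic carbon of 9 attacks one acid chloride of 7 (or the chlorocarbonyl ketene formed from it by loss of HCl), and loss of TMSCl gives diketo acid chloride 10, which makes C4'–C5'. The enol oxygen of the new 1,3-diketone then adds to the second acid chloride and expels chloride, closing the pyrone ring by a 6-exo-trig addition–elimination that makes O1'–C2'; tautomerisation gives the 4-hydroxy-2-pyrone. The closest known reaction type is the condensation of malonyl dichlorides, substituted ones included, with silyl enol ethers to give 4-hydroxy-2-pyrones. No stereocentre is formed, and those of 10 vanish on enolisation. Only chemoselectivity is needed: C-first and O-first acylation converge on 11, the symmetrical ketone allows one enol regiochemistry, and both positions ortho to the benzylic carbon carry oxygen, so no ring carbon is within reach of the acid chlorides. Low temperature and the absence of a Lewis acid should keep the benzyl ether oxygens from attacking.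

Step 7
Reactants: 11 6-ethyl-4-hydroxy-5-methyl-3-[2,4,6-tris(benzyloxy)benzyl]-2H-pyran-2-one
Product: 12 6-ethyl-4-hydroxy-5-methyl-3-(2,4,6-trihydroxybenzyl)-2H-pyran-2-one
Conditions: H2 (1 atm), 10% Pd/C, EtOAc/MeOH, rt
Reagents that add atoms: none
Why: Hydrogenolysis of the three aryl benzyl ethers, under which the fully substituted pyrone and the methylene bridge should be inert; the air-sensitive symmetrical triol is used at once.

Step 8
Reactants: 12 6-ethyl-4-hydroxy-5-methyl-3-(2,4,6-trihydroxybenzyl)-2H-pyran-2-one; 13 (R)-2-methylbutanoic acid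
Product: 15 6-ethyl-4-hydroxy-5-methyl-3-{2,4,6-trihydroxy-3-[(2R)-2-methylbutanoyl]benzyl}-2H-pyran-2-one, via (R)-2-methylbutanoyl chloride 14 (not isolated)
Conditions: 13 (1.3 equiv), (COCl)2 (1.2 equiv), DMF (cat.), CH2Cl2, 0 °C to rt; then 12, AlCl3 (5 equiv), CH2Cl2/PhNO2, 0 °C to rt; ice-cold aq. HCl (1 M), then brief aq. NaHCO3/MeOH
Reagents that add atoms: none
Why: Friedel–Crafts acylation of a phloroglucinol, in which the two free ring positions of 12 are equivalent, the first acyl group deactivates the ring against a second, and the stereocentre of 13 should pass unchanged because neither the acylium ion nor the aluminium-bound chelated ketone enolises readily at or below room temperature (the acid is kept in excess over oxalyl chloride so that none reaches the arene).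

Step 9
Reactants: 16 2-methyl-2-vinyloxirane (isoprene monoxide, racemic)
Product: 17 (E)-4-chloro-2-methylbut-2-en-1-ol
Conditions: TiCl4 (1.1 equiv), CH2Cl2, −90 to −78 °C; aq. HCl
Reagents that add atoms: titanium tetrachloride, Cl[Ti](Cl)(Cl)Cl
Why: Lewis-acid-promoted SN2' opening of a vinyl epoxide, in which chloride is delivered to the vinyl terminus and the E allylic alkoxide is the expected main product; the stereocentre of 16 is destroyed.

Step 10
Reactants: 17 (E)-4-chloro-2-methylbut-2-en-1-ol
Product: 18 (E)-4-chloro-2-methylbut-2-en-1-yl methyl carbonate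
Conditions: ClCO2Me, pyridine, CH2Cl2, 0 °C
Reagents that add atoms: methyl chloroformate, COC(Cl)=O
Why: Carbonate formation by acylation of the primary allylic alcohol with a chloroformate, which leaves the allylic chloride untouched at 0 °C.

Step 11
Reactants: 15 6-ethyl-4-hydroxy-5-methyl-3-{2,4,6-trihydroxy-3-[(2R)-2-methylbutanoyl]benzyl}-2H-pyran-2-one; 18 (E)-4-chloro-2-methylbut-2-en-1-yl methyl carbonate
Product: 19 methyl (2E)-4-{3-[(6-ethyl-4-hydroxy-5-methyl-2-oxo-2H-pyran-3-yl)methyl]-2,4,6-trihydroxy-5-[(2R)-2-methylbutanoyl]phenyl}-2-methylbut-2-en-1-yl carbonate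
Conditions: 18 (1.1 equiv), DBU (2.2 equiv), THF, 0 °C to rt
Reagents that add atoms: none
Why: C-Alkylation of an acylphloroglucinol phenoxide by SN2 at the primary allylic chloride, in which the phloroglucinolate reacts as a vinylogous 1,3-dicarbonyl enolate at its only unsubstituted ring carbon while the pyronate is a weaker, fully substituted nucleophile; the E geometry is retained and the carbonate, a poor leaving group without palladium, should survive.

Step 12
Reactants: 19 methyl (2E)-4-{3-[(6-ethyl-4-hydroxy-5-methyl-2-oxo-2H-pyran-3-yl)methyl]-2,4,6-trihydroxy-5-[(2R)-2-methylbutanoyl]phenyl}-2-methylbut-2-en-1-yl carbonate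
Product: 20 6-ethyl-4-hydroxy-5-methyl-3-{[(2R)-4,6-dihydroxy-5-[(2R)-2-methylbutanoyl]-2-(prop-1-en-2-yl)-2,3-dihydro-1-benzofuran-7-yl]methyl}-2H-pyran-2-one (target)
Conditions: Pd2(dba)3·CHCl3 (2.5 mol%), (1R,2R)-N,N'-bis[2-(diphenylphosphino)benzoyl]cyclohexane-1,2-diamine [(R,R)-DACH-phenyl ligand] (7.5 mol%), CH2Cl2 (0.02 M), rt
Reagents that add atoms: none
Why: Intramolecular asymmetric Tsuji–Trost etherification, in which zerovalent palladium ionises the allylic carbonate with loss of CO2 and methoxide and the phenol para to the acyl group, the most acidic one and not needed for the ketone chelate, attacks the internal allyl terminus in a 5-exo closure; the new C2 stereocentre is set by the chiral pocket of the (R,R) ligand, which for E-configured 2-methylbut-2-enyl carbonates of ortho-substituted phenols is expected to give R (to be confirmed on a model, the enantiomeric ligand being equally available), and the remote acyl stereocentre is untouched.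

Compound list
1 | 2,4,6-trihydroxybenzaldehyde | O=Cc1c(O)cc(O)cc1O | starting material
2 | 2,4,6-tris(benzyloxy)benzaldehyde | O=Cc1c(OCc2ccccc2)cc(OCc2ccccc2)cc1OCc1ccccc1 | intermediate
3 | Meldrum's acid | CC1(C)OC(=O)CC(=O)O1 | starting material
4 | 5-[2,4,6-tris(benzyloxy)benzylidene]-2,2-dimethyl-1,3-dioxane-4,6-dione (arylidene Meldrum's acid, formed in the flask) | CC1(C)OC(=O)C(=Cc2c(OCc3ccccc3)cc(OCc3ccccc3)cc2OCc2ccccc2)C(=O)O1 | intermediate
5 | 5-[2,4,6-tris(benzyloxy)benzyl]-2,2-dimethyl-1,3-dioxane-4,6-dione | CC1(C)OC(=O)C(Cc2c(OCc3ccccc3)cc(OCc3ccccc3)cc2OCc2ccccc2)C(=O)O1 | intermediate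
6 | 2-[2,4,6-tris(benzyloxy)benzyl]malonic acid | OC(=O)C(Cc1c(OCc2ccccc2)cc(OCc2ccccc2)cc1OCc1ccccc1)C(=O)O | intermediate
7 | 2-[2,4,6-tris(benzyloxy)benzyl]malonyl dichloride | O=C(Cl)C(Cc1c(OCc2ccccc2)cc(OCc2ccccc2)cc1OCc1ccccc1)C(Cl)=O | intermediate
8 | 3-pentanone | CCC(=O)CC | starting material
9 | (Z)-trimethyl(pent-2-en-3-yloxy)silane | C/C=C(/CC)O[Si](C)(C)C | intermediate
10 | 4-methyl-3,5-dioxo-2-[2,4,6-tris(benzyloxy)benzyl]heptanoyl chloride (diketo acid chloride, formed in the flask) | CCC(=O)C(C)C(=O)C(Cc1c(OCc2ccccc2)cc(OCc2ccccc2)cc1OCc1ccccc1)C(Cl)=O | intermediate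
11 | 6-ethyl-4-hydroxy-5-methyl-3-[2,4,6-tris(benzyloxy)benzyl]-2H-pyran-2-one | CCc1oc(=O)c(Cc2c(OCc3ccccc3)cc(OCc3ccccc3)cc2OCc2ccccc2)c(O)c1C | intermediate
12 | 6-ethyl-4-hydroxy-5-methyl-3-(2,4,6-trihydroxybenzyl)-2H-pyran-2-one | CCc1oc(=O)c(Cc2c(O)cc(O)cc2O)c(O)c1C | intermediate
13 | (R)-2-methylbutanoic acid | OC(=O)[C@H](C)CC | starting material
14 | (R)-2-methylbutanoyl chloride (formed in the flask) | ClC(=O)[C@H](C)CC | intermediate
15 | 6-ethyl-4-hydroxy-5-methyl-3-{2,4,6-trihydroxy-3-[(2R)-2-methylbutanoyl]benzyl}-2H-pyran-2-one | CCc1oc(=O)c(Cc2c(O)cc(O)c(C(=O)[C@H](C)CC)c2O)c(O)c1C | intermediate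
16 | 2-methyl-2-vinyloxirane (racemic) | C=CC1(C)CO1 | starting material
17 | (E)-4-chloro-2-methylbut-2-en-1-ol | OC/C(C)=C/CCl | intermediate
18 | (E)-4-chloro-2-methylbut-2-en-1-yl methyl carbonate | COC(=O)OC/C(C)=C/CCl | intermediate
19 | methyl (2E)-4-{3-[(6-ethyl-4-hydroxy-5-methyl-2-oxo-2H-pyran-3-yl)methyl]-2,4,6-trihydroxy-5-[(2R)-2-methylbutanoyl]phenyl}-2-methylbut-2-en-1-yl carbonate | COC(=O)OC/C(C)=C/Cc1c(O)c(C(=O)[C@H](C)CC)c(O)c(Cc2c(O)c(C)c(CC)oc2=O)c1O | intermediate
20 | 6-ethyl-4-hydroxy-5-methyl-3-{[(2R)-4,6-dihydroxy-5-[(2R)-2-methylbutanoyl]-2-(prop-1-en-2-yl)-2,3-dihydro-1-benzofuran-7-yl]methyl}-2H-pyran-2-one | C=C(C)[C@H]1Cc2c(O)c(C(=O)[C@H](C)CC)c(O)c(Cc3c(O)c(C)c(CC)oc3=O)c2O1 | target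

Total step count: 12.
Longest linear sequence: 9 steps (steps 1, 2, 3, 4, 6, 7, 8, 11, 12); steps 5 and 9–10 are side branches.

Steps most likely to fail

Step 6. The diacid chloride may be consumed before it meets the enol ether. An ortho benzyloxy oxygen can attack the neighbouring acid chloride with loss of benzyl chloride, the derived chlorocarbonyl ketene can oligomerise or acylate the activated ring of a second molecule, and HCl can desilylate 9 too early. Fallback, from 2 back to 11 without any acid chloride: Knoevenagel condensation of 2 with methyl 3-oxopentanoate (piperidine, AcOH), followed in the same flask by Hantzsch ester reduction, would give methyl 3-oxo-2-[2,4,6-tris(benzyloxy)benzyl]pentanoate F1. Its dianion (NaH, then n-BuLi, THF, 0 to −78 °C) would be acylated at C4 with N-methoxy-N-methylpropanamide to give methyl 4-methyl-3,5-dioxo-2-[2,4,6-tris(benzyloxy)benzyl]heptanoate F2. DBU in hot toluene would then close the lactone of this 3,5-dioxo ester with loss of methanol, rejoining the route at 11.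

Step 11. Alkylation may go to oxygen (phenol or pyrone) or to an already substituted carbon (dearomatisation of the arene, quaternisation at C3'). The carbonate may be transferred to a phenoxide, and long exposure to base may split the methylene bridge by retro-Michael fragmentation. Fallback, from 15 to 20: alkylation of 15 with the free chloro alcohol 17 in cold dilute aq. KOH, a protic medium that favours C-alkylation and an electrophile with no base-labile group, would give 6-ethyl-4-hydroxy-3-{2,4,6-trihydroxy-3-[(2E)-4-hydroxy-3-methylbut-2-en-1-yl]-5-[(2R)-2-methylbutanoyl]benzyl}-5-methyl-2H-pyran-2-one F3. Immobilised Candida antarctica lipase B with vinyl acetate in THF would acetylate only the aliphatic hydroxyl, giving the allylic acetate of F3 F4. F4 would be cyclised under the catalyst system of step 12 with Et3N added, coming back to the route at 20.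

Step 12. Ring closure may take place through the phenol ortho to the acyl group instead of the para one. Facial discrimination by the ligand may be insufficient on so crowded a phenol, and intermolecular allylation may compete; any C2 epimer would be a diastereomer of 20. Fallback, from 15 to 20 by epoxide opening and dehydration:
- Prenyl bromide in cold aq. KOH would give 6-ethyl-4-hydroxy-5-methyl-3-{2,4,6-trihydroxy-3-(3-methylbut-2-en-1-yl)-5-[(2R)-2-methylbutanoyl]benzyl}-2H-pyran-2-one F5.
- Ac2O/pyridine would give the tetraacetate of F5 F6.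
- Shi epoxidation with the L-fructose-derived ketone (KHSO5 as 2KHSO5·KHSO4·K2SO4, NaHCO3-buffered aq. MeCN, 0 °C) should give the tetraacetate bearing a [(2S)-3,3-dimethyloxiran-2-yl]methyl group F7. The S epoxide follows from the enantiomer of the catalyst that gives R epoxides with this olefin class.
- K2CO3/MeOH would remove the acetates, the one para to the ketone first, and the freed phenoxide would open the epoxide 5-exo with inversion. This gives 6-ethyl-4-hydroxy-3-{[(2R)-4,6-dihydroxy-2-(2-hydroxypropan-2-yl)-5-[(2R)-2-methylbutanoyl]-2,3-dihydro-1-benzofuran-7-yl]methyl}-5-methyl-2H-pyran-2-one F8.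
- Ac2O/pyridine would cap the two phenols and the pyrone hydroxyl, giving the triacetate of F8 F9.
- Burgess reagent in toluene at 50 °C would dehydrate the tertiary alcohol to the triacetate of 20 F10.
- K2CO3/MeOH at 0 °C would return to the route at 20.

Further compounds
F1 | step 6 | methyl 3-oxo-2-[2,4,6-tris(benzyloxy)benzyl]pentanoate | CCC(=O)C(Cc1c(OCc2ccccc2)cc(OCc2ccccc2)cc1OCc1ccccc1)C(=O)OC
F2 | step 6 | methyl 4-methyl-3,5-dioxo-2-[2,4,6-tris(benzyloxy)benzyl]heptanoate | CCC(=O)C(C)C(=O)C(Cc1c(OCc2ccccc2)cc(OCc2ccccc2)cc1OCc1ccccc1)C(=O)OC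
F3 | step 11 | 6-ethyl-4-hydroxy-3-{2,4,6-trihydroxy-3-[(2E)-4-hydroxy-3-methylbut-2-en-1-yl]-5-[(2R)-2-methylbutanoyl]benzyl}-5-methyl-2H-pyran-2-one | OC/C(C)=C/Cc1c(O)c(C(=O)[C@H](C)CC)c(O)c(Cc2c(O)c(C)c(CC)oc2=O)c1O
F4 | step 11 | allylic acetate of F3 | CC(=O)OC/C(C)=C/Cc1c(O)c(C(=O)[C@H](C)CC)c(O)c(Cc2c(O)c(C)c(CC)oc2=O)c1O
F5 | step 12 | 6-ethyl-4-hydroxy-5-methyl-3-{2,4,6-trihydroxy-3-(3-methylbut-2-en-1-yl)-5-[(2R)-2-methylbutanoyl]benzyl}-2H-pyran-2-one | CC(C)=CCc1c(O)c(C(=O)[C@H](C)CC)c(O)c(Cc2c(O)c(C)c(CC)oc2=O)c1O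
F6 | step 12 | tetraacetate of F5 (three phenols and the pyrone hydroxyl) | CC(C)=CCc1c(OC(C)=O)c(C(=O)[C@H](C)CC)c(OC(C)=O)c(Cc2c(OC(C)=O)c(C)c(CC)oc2=O)c1OC(C)=O
F7 | step 12 | tetraacetate with the prenyl group as its (2S)-3,3-dimethyloxiran-2-ylmethyl epoxide | CC1(C)O[C@H]1Cc1c(OC(C)=O)c(C(=O)[C@H](C)CC)c(OC(C)=O)c(Cc2c(OC(C)=O)c(C)c(CC)oc2=O)c1OC(C)=O
F8 | step 12 | 6-ethyl-4-hydroxy-3-{[(2R)-4,6-dihydroxy-2-(2-hydroxypropan-2-yl)-5-[(2R)-2-methylbutanoyl]-2,3-dihydro-1-benzofuran-7-yl]methyl}-5-methyl-2H-pyran-2-one | CC(C)(O)[C@H]1Cc2c(O)c(C(=O)[C@H](C)CC)c(O)c(Cc3c(O)c(C)c(CC)oc3=O)c2O1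
F9 | step 12 | triacetate of F8 (two phenols and the pyrone hydroxyl) | CC(C)(O)[C@H]1Cc2c(OC(C)=O)c(C(=O)[C@H](C)CC)c(OC(C)=O)c(Cc3c(OC(C)=O)c(C)c(CC)oc3=O)c2O1
F10 | step 12 | triacetate of 20 (two phenols and the pyrone hydroxyl) | C=C(C)[C@H]1Cc2c(OC(C)=O)c(C(=O)[C@H](C)CC)c(OC(C)=O)c(Cc3c(OC(C)=O)c(C)c(CC)oc3=O)c2O1
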